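**Retrosynthetic overview**
1. The C1–OAr ether is made last by Mitsunobu coupling of hydrangetin 22 with epoxy alcohol 21; the coumarin is bought intact.
2. Epoxide 21 comes from tetraol lactone 18 by primary tosylation and Payne rearrangement; the epoxide oxygen is the C3 oxygen, and C2 is inverted.
3. Lactone 18 comes from β-hydroxy ketone 16 by a 1,3-anti reduction (sets the lactone CH–O) and lactonisation onto the lactate dioxolanone; 16 comes from isoxazoline 14.
4. Isoxazoline 14 is the key ring: a nitrile oxide [3+2] cycloaddition between the lactate-derived oxime 7 and the glycerate-derived isopropenyl dioxolane 11 forms the C–C bond and the tertiary C–O bond.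
5. Ring order: dioxolanone (temporary) → isoxazoline → γ-lactone → epoxide. The two bought stereocentres are (S)-lactic acid and methyl (S)-glycerate acetonide.

Assumption: 7-hydroxy-8-methoxycoumarin (22, hydrangetin) and methyl (S)-2,2-dimethyl-1,3-dioxolane-4-carboxylate (8) are bought as catalogue compounds.

**Route**

Step 1
Reactants: 1 (S)-lactic acid; 2 pivaldehyde
Product: 3 (2S,5S)-2-tert-butyl-5-methyl-1,3-dioxolan-4-one
Conditions: TsOH·H2O (cat.), H2SO4 (cat.), pentane, reflux, Dean–Stark; recrystallise at −78 °C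
Reagents that add atoms: none
Why: Acid-catalysed acetalisation (Seebach dioxolanone formation) under thermodynamic control gives the cis acetal, whose new acetal centre is set by the lactic acid centre and purified by crystallisation.

Step 2
Reactants: 3 (2S,5S)-2-tert-butyl-5-methyl-1,3-dioxolan-4-one; 4 allyl bromide
Product: 5 (2S,5R)-2-tert-butyl-5-methyl-5-(prop-2-en-1-yl)-1,3-dioxolan-4-one
Conditions: LDA, THF, −78 °C; allyl bromide, −78 → −30 °C
Reagents that add atoms: none
Why: Seebach self-regeneration-of-stereocentres enolate alkylation: the allyl group enters anti to the tert-butyl group and so replaces the original H with net retention, fixing the future α-hydroxy-α-methyl lactone carbon as R.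

Step 3
Reactants: 5 (2S,5R)-2-tert-butyl-5-methyl-5-(prop-2-en-1-yl)-1,3-dioxolan-4-one
Product: 7 (2S,5R)-2-tert-butyl-5-[2-(hydroxyimino)ethyl]-5-methyl-1,3-dioxolan-4-one, via aldehyde 6 (not isolated)
Conditions: O3, CH2Cl2/MeOH, −78 °C; Me2S, → rt; then NH2OH·HCl, NaOAc, rt
Reagents that add atoms: ozone, [O-][O+]=O (its oxygen is carried in 6 only); hydroxylamine hydrochloride, NO.Cl
Why: Ozonolysis with reductive work-up followed by oxime condensation converts the allyl group into the nitrile oxide precursor without touching a stereocentre.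

Step 4
Reactants: 8 methyl (4S)-2,2-dimethyl-1,3-dioxolane-4-carboxylate
Product: 10 1-[(4S)-2,2-dimethyl-1,3-dioxolan-4-yl]ethan-1-one, via Weinreb amide 9 (not isolated)
Conditions: MeNH(OMe)·HCl, i-PrMgCl, THF, −20 °C; then MeMgBr, −20 → 0 °C; aq NH4Cl
Reagents that add atoms: N,O-dimethylhydroxylamine hydrochloride, CNOC.Cl (carried in 9 only); methylmagnesium bromide, C[Mg]Br
Why: Weinreb ketone synthesis: the chelated tetrahedral intermediate stops at the methyl ketone, and the α-alkoxy stereocentre is not epimerised at low temperature.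

Step 5
Reactants: 10 1-[(4S)-2,2-dimethyl-1,3-dioxolan-4-yl]ethan-1-one
Product: 11 (4R)-2,2-dimethyl-4-(prop-1-en-2-yl)-1,3-dioxolane
Conditions: Ph3PCH3Br, KHMDS, THF, 0 °C; add 10 at −78 °C → rt
Reagents that add atoms: methyltriphenylphosphonium bromide, C[P+](c1ccccc1)(c1ccccc1)c1ccccc1.[Br-]
Why: Wittig methylenation with a salt-free ylide at low temperature gives the 1,1-disubstituted alkene with the allylic stereocentre retained (the descriptor changes to R only through CIP priorities).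

Step 6
Reactants: 7 (2S,5R)-2-tert-butyl-5-[2-(hydroxyimino)ethyl]-5-methyl-1,3-dioxolan-4-one; 11 (4R)-2,2-dimethyl-4-(prop-1-en-2-yl)-1,3-dioxolane (2 equiv)
Product: 14 (2S,5R)-2-tert-butyl-5-({(5R)-5-[(4S)-2,2-dimethyl-1,3-dioxolan-4-yl]-5-methyl-4,5-dihydro-1,2-oxazol-3-yl}methyl)-5-methyl-1,3-dioxolan-4-one, via hydroximoyl chloride 12 (not isolated), via nitrile oxide 13 (not isolated)
Conditions: NCS, DMF, rt; then 11, Et3N (syringe pump), DMF/CH2Cl2, 0 °C → rt
Reagents that add atoms: N-chlorosuccinimide, O=C1CCC(=O)N1Cl (chlorine carried in 12 only)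
Why: Huisgen nitrile oxide–alkene [3+2] cycloaddition: oxygen adds to the substituted alkene carbon (5,5-disubstituted isoxazoline), and the inside-alkoxy effect of the dioxolane centre directs attack to give the anti (erythro) adduct, which sets the future quaternary epoxide carbon.

Step 7
Reactants: 14 (isoxazoline)
Product: 16 (2S,5R)-2-tert-butyl-5-{(4R)-4-[(4S)-2,2-dimethyl-1,3-dioxolan-4-yl]-4-hydroxy-2-oxopentyl}-5-methyl-1,3-dioxolan-4-one, via β-hydroxy imine 15 (not isolated)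
Conditions: H2 (1 atm), Raney Ni, B(OH)3, MeOH/H2O (5:1), rt
Reagents that add atoms: water, O
Why: Curran N–O hydrogenolysis with buffered hydrolysis of the β-hydroxy imine unveils the aldol-type β-hydroxy ketone without retro-aldol cleavage or change at any stereocentre.

Step 8
Reactants: 16 (β-hydroxy ketone)
Product: 18 (3R,5R)-3-hydroxy-3-methyl-5-[(2R,3S)-2,3,4-trihydroxy-2-methylbutyl]oxolan-2-one, via anti-1,3-diol 17 (not isolated)
Conditions: Me4NBH(OAc)3, MeCN/AcOH (1:1), −30 °C; then 2 M aq HCl, THF, rt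
Reagents that add atoms: none
Why: Evans–Saksena hydroxyl-directed reduction delivers hydride intramolecularly from the tertiary alkoxyborohydride to give the 1,3-anti diol; acid then drives translactonisation onto the dioxolanone (pivaldehyde lost, retention at the carbinol) and removes the acetonide.

Step 9
Reactants: 18 (tetraol lactone)
Product: 21 (3R,5S)-3-hydroxy-5-{[(2R,3R)-3-(hydroxymethyl)-2-methyloxiran-2-yl]methyl}-3-methyloxolan-2-one, via primary tosylate 19 (not isolated), via terminal epoxide 20 (not isolated)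
Conditions: TsCl (1.05 equiv), Bu2SnO (cat.), Et3N, MeCN, 0 °C → rt; then t-BuOK, THF, 0 °C
Reagents that add atoms: p-toluenesulfonyl chloride, Cc1ccc(cc1)S(Cl)(=O)=O (tosyl group carried in 19 only)
Why: Tin-catalysed primary tosylation and base closure give the terminal epoxide, which undergoes Payne rearrangement: the tertiary alkoxide opens it at the CH carbon with inversion, giving the thermodynamically favoured trisubstituted (2R,3R)-epoxide and primary alkoxide.

Step 10
Reactants: 21 (epoxy alcohol); 22 7-hydroxy-8-methoxy-2H-chromen-2-one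
Product: 23 7-{[(2R,3R)-3-{[(2S,4R)-4-hydroxy-4-methyl-5-oxooxolan-2-yl]methyl}-3-methyloxiran-2-yl]methoxy}-8-methoxy-2H-chromen-2-one
Conditions: PPh3, DIAD, THF, 0 °C → rt
Reagents that add atoms: none
Why: Mitsunobu etherification joins the primary epoxy alcohol to the acidic 7-OH of the coumarin at a non-stereogenic CH2, leaving the epoxide, lactone and tertiary alcohol untouched.

**Compound list**
1 | (S)-lactic acid, (2S)-2-hydroxypropanoic acid | C[C@H](O)C(=O)O | starting material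
2 | pivaldehyde, 2,2-dimethylpropanal | CC(C)(C)C=O | starting material
3 | (2S,5S)-2-tert-butyl-5-methyl-1,3-dioxolan-4-one (cis) | C[C@@H]1O[C@H](C(C)(C)C)OC1=O | intermediate
4 | allyl bromide, 3-bromoprop-1-ene | C=CCBr | starting material
5 | (2S,5R)-2-tert-butyl-5-methyl-5-(prop-2-en-1-yl)-1,3-dioxolan-4-one | C[C@]1(CC=C)O[C@H](C(C)(C)C)OC1=O | intermediate
6 | (2S,5R)-2-tert-butyl-5-methyl-5-(2-oxoethyl)-1,3-dioxolan-4-one | C[C@]1(CC=O)O[C@H](C(C)(C)C)OC1=O | intermediate
7 | (2S,5R)-2-tert-butyl-5-[2-(hydroxyimino)ethyl]-5-methyl-1,3-dioxolan-4-one (E/Z mixture) | C[C@]1(CC=NO)O[C@H](C(C)(C)C)OC1=O | intermediate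
8 | methyl (4S)-2,2-dimethyl-1,3-dioxolane-4-carboxylate | COC(=O)[C@@H]1COC(C)(C)O1 | starting material
9 | (4S)-N-methoxy-N,2,2-trimethyl-1,3-dioxolane-4-carboxamide | CON(C)C(=O)[C@@H]1COC(C)(C)O1 | intermediate
10 | 1-[(4S)-2,2-dimethyl-1,3-dioxolan-4-yl]ethan-1-one | CC(=O)[C@@H]1COC(C)(C)O1 | intermediate
11 | (4R)-2,2-dimethyl-4-(prop-1-en-2-yl)-1,3-dioxolane | C=C(C)[C@@H]1COC(C)(C)O1 | intermediate
12 | 2-[(2S,4R)-2-tert-butyl-4-methyl-5-oxo-1,3-dioxolan-4-yl]-N-hydroxyethanimidoyl chloride | C[C@]1(CC(Cl)=NO)O[C@H](C(C)(C)C)OC1=O | intermediate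
13 | 2-[(2S,4R)-2-tert-butyl-4-methyl-5-oxo-1,3-dioxolan-4-yl]acetonitrile oxide | C[C@]1(CC#[N+][O-])O[C@H](C(C)(C)C)OC1=O | intermediate
14 | (2S,5R)-2-tert-butyl-5-({(5R)-5-[(4S)-2,2-dimethyl-1,3-dioxolan-4-yl]-5-methyl-4,5-dihydro-1,2-oxazol-3-yl}methyl)-5-methyl-1,3-dioxolan-4-one | C[C@]1(CC2=NO[C@@](C)([C@@H]3COC(C)(C)O3)C2)O[C@H](C(C)(C)C)OC1=O | intermediate
15 | (2S,5R)-2-tert-butyl-5-{(4R)-4-[(4S)-2,2-dimethyl-1,3-dioxolan-4-yl]-4-hydroxy-2-iminopentyl}-5-methyl-1,3-dioxolan-4-one | C[C@]1(CC(=N)C[C@@](C)(O)[C@@H]2COC(C)(C)O2)O[C@H](C(C)(C)C)OC1=O | intermediate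
16 | (2S,5R)-2-tert-butyl-5-{(4R)-4-[(4S)-2,2-dimethyl-1,3-dioxolan-4-yl]-4-hydroxy-2-oxopentyl}-5-methyl-1,3-dioxolan-4-one | C[C@]1(CC(=O)C[C@@](C)(O)[C@@H]2COC(C)(C)O2)O[C@H](C(C)(C)C)OC1=O | intermediate
17 | (2S,5R)-2-tert-butyl-5-{(2R,4R)-4-[(4S)-2,2-dimethyl-1,3-dioxolan-4-yl]-2,4-dihydroxypentyl}-5-methyl-1,3-dioxolan-4-one | C[C@]1(C[C@H](O)C[C@@](C)(O)[C@@H]2COC(C)(C)O2)O[C@H](C(C)(C)C)OC1=O | intermediate
18 | (3R,5R)-3-hydroxy-3-methyl-5-[(2R,3S)-2,3,4-trihydroxy-2-methylbutyl]oxolan-2-one | OC[C@H](O)[C@](C)(O)C[C@@H]1C[C@@](C)(O)C(=O)O1 | intermediate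
19 | (2S,3R)-2,3-dihydroxy-4-[(2R,4R)-4-hydroxy-4-methyl-5-oxooxolan-2-yl]-3-methylbutyl 4-methylbenzenesulfonate | Cc1ccc(cc1)S(=O)(=O)OC[C@H](O)[C@](C)(O)C[C@@H]1C[C@@](C)(O)C(=O)O1 | intermediate
20 | (3R,5R)-3-hydroxy-5-{(2R)-2-hydroxy-2-[(2S)-oxiran-2-yl]propyl}-3-methyloxolan-2-one | C1O[C@@H]1[C@](C)(O)C[C@@H]2C[C@@](C)(O)C(=O)O2 | intermediate
21 | (3R,5S)-3-hydroxy-5-{[(2R,3R)-3-(hydroxymethyl)-2-methyloxiran-2-yl]methyl}-3-methyloxolan-2-one | OC[C@H]1O[C@]1(C)C[C@@H]1C[C@@](C)(O)C(=O)O1 | intermediate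
22 | 7-hydroxy-8-methoxy-2H-chromen-2-one (hydrangetin) | COc1c(O)ccc2ccc(=O)oc12 | starting material
23 | 7-{[(2R,3R)-3-{[(2S,4R)-4-hydroxy-4-methyl-5-oxooxolan-2-yl]methyl}-3-methyloxiran-2-yl]methoxy}-8-methoxy-2H-chromen-2-one | COc1c(OC[C@H]2O[C@]2(C)C[C@@H]2C[C@@](C)(O)C(=O)O2)ccc2ccc(=O)oc12 | target

**Totals**
Total step count: 10.
Longest linear sequence: 8 steps (steps 1, 2, 3, 6, 7, 8, 9, 10; 1 → 3 → 5 → 7 → 14 → 16 → 18 → 21 → 23).

**Three steps most likely to fail, with fallbacks**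

Step 6 (cycloaddition). The facial selectivity on the isopropenyl dioxolane is predicted from the inside-alkoxy model rather than known for this substrate, and is probably only moderate (I would expect roughly 4–6:1, with chromatographic separation). The aliphatic nitrile oxide can also dimerise. The fallback builds the same tertiary carbinol by an open-chain Felkin–Anh addition instead of a cycloaddition. It sets out from 3 and 10 and comes back at 16. The lithium enolate of 3 (LDA, THF, −78 °C) is alkylated with 2-(chloromethyl)-3-(trimethylsilyl)prop-1-ene/NaI to give the allylsilane (2S,5R)-2-tert-butyl-5-methyl-5-{2-[(trimethylsilyl)methyl]prop-2-en-1-yl}-1,3-dioxolan-4-one F1. A BF3·OEt2-promoted Hosomi–Sakurai addition of F1 to ketone 10 (CH2Cl2, −78 °C; monodentate Lewis acid, attack anti to the dioxolane C–O) gives the methylidene tertiary alcohol F2. Ozonolysis of its 1,1-disubstituted alkene (O3, CH2Cl2, −78 °C; Me2S) gives β-hydroxy ketone 16.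

Step 8 (anti reduction). A tertiary carbinol exchanges slowly onto boron and discriminates only between methyl and the dioxolanyl group, so the anti:syn ratio may be modest. The fallback uses the chelate-controlled syn reduction and corrects the carbinol centre by an invertive lactonisation. It sets out from 16 and comes back at 18. Narasaka–Prasad reduction (Et2BOMe, NaBH4, THF/MeOH, −78 °C) gives the syn-1,3-diol F3. This is mesylated at once at the secondary hydroxyl (MsCl, Et3N, CH2Cl2, −20 °C), before it can lactonise with retention, to give the mesylate F4. LiOH in THF/H2O opens the dioxolanone, and the carboxylate displaces the mesylate with inversion to give the lactone acetonide F5. Aqueous HCl/THF then gives 18.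

Step 9 (tosylation/Payne cascade). The risks are over-tosylation, incomplete epoxide migration and base damage to the lactone. The fallback replaces the migration by a direct 3-exo displacement at the activated secondary carbon. It sets out from 18 and comes back at 21. TBDPSCl/imidazole (DMF, 0 °C) protects the primary hydroxyl to give the silyl ether F6. MsCl/Et3N (CH2Cl2, −20 °C) activates the only secondary hydroxyl to give the mesylate F7. K2CO3/MeOH (0 °C) lets the tertiary alkoxide displace the mesylate with inversion to give the silyl-protected epoxide F8. TBAF (THF, 0 °C) then gives 21.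

**Further compounds**
F1 | step 6 | (2S,5R)-2-tert-butyl-5-methyl-5-{2-[(trimethylsilyl)methyl]prop-2-en-1-yl}-1,3-dioxolan-4-one | C[C@]1(CC(=C)C[Si](C)(C)C)O[C@H](C(C)(C)C)OC1=O
F2 | step 6 | (2S,5R)-2-tert-butyl-5-{(4R)-4-[(4S)-2,2-dimethyl-1,3-dioxolan-4-yl]-4-hydroxy-2-methylidenepentyl}-5-methyl-1,3-dioxolan-4-one | C[C@]1(CC(=C)C[C@@](C)(O)[C@@H]2COC(C)(C)O2)O[C@H](C(C)(C)C)OC1=O
F3 | step 8 | (2S,5R)-2-tert-butyl-5-{(2S,4R)-4-[(4S)-2,2-dimethyl-1,3-dioxolan-4-yl]-2,4-dihydroxypentyl}-5-methyl-1,3-dioxolan-4-one | C[C@]1(C[C@@H](O)C[C@@](C)(O)[C@@H]2COC(C)(C)O2)O[C@H](C(C)(C)C)OC1=O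
F4 | step 8 | (2S,4R)-1-[(2S,4R)-2-tert-butyl-4-methyl-5-oxo-1,3-dioxolan-4-yl]-4-[(4S)-2,2-dimethyl-1,3-dioxolan-4-yl]-4-hydroxypentan-2-yl methanesulfonate | C[C@]1(C[C@@H](OS(C)(=O)=O)C[C@@](C)(O)[C@@H]2COC(C)(C)O2)O[C@H](C(C)(C)C)OC1=O
F5 | step 8 | (3R,5R)-5-{(2R)-2-[(4S)-2,2-dimethyl-1,3-dioxolan-4-yl]-2-hydroxypropyl}-3-hydroxy-3-methyloxolan-2-one | CC1(C)OC[C@H](O1)[C@](C)(O)C[C@@H]2C[C@@](C)(O)C(=O)O2
F6 | step 9 | (3R,5R)-5-[(2R,3S)-4-[(tert-butyldiphenylsilyl)oxy]-2,3-dihydroxy-2-methylbutyl]-3-hydroxy-3-methyloxolan-2-one | CC(C)(C)[Si](OC[C@H](O)[C@](C)(O)C[C@@H]1C[C@@](C)(O)C(=O)O1)(c1ccccc1)c1ccccc1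
F7 | step 9 | (2S,3R)-1-[(tert-butyldiphenylsilyl)oxy]-3-hydroxy-4-[(2R,4R)-4-hydroxy-4-methyl-5-oxooxolan-2-yl]-3-methylbutan-2-yl methanesulfonate | CC(C)(C)[Si](OC[C@H](OS(C)(=O)=O)[C@](C)(O)C[C@@H]1C[C@@](C)(O)C(=O)O1)(c1ccccc1)c1ccccc1
F8 | step 9 | (3R,5S)-5-{[(2R,3R)-3-{[(tert-butyldiphenylsilyl)oxy]methyl}-2-methyloxiran-2-yl]methyl}-3-hydroxy-3-methyloxolan-2-one | CC(C)(C)[Si](OC[C@H]1O[C@]1(C)C[C@@H]1C[C@@](C)(O)C(=O)O1)(c1ccccc1)c1ccccc1
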